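How much left-handed product stands in violet and in teal at their end times, and which hand leads?

- which of the two there is more of at the end, violet (left-handed product / right-handed product)
- which of the two there is more of at the end, teal (left-handed product / right-handed product)
- how much left-handed product is there at the end, in percent of the left-handed substrate and right-handed substrate together charged: violet
- how much left-handed product is there at the end, in percent of the left-handed substrate and right-handed substrate together charged: teal

| flask | left-handed substrate | right-handed substrate | solid reagent | precatalyst | remark | time |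
|---|---|---|---|---|---|---|
| Thursday's | 14 mM | 14 mM | 20 mM | 0.50 mM | run made earlier |  |
| Wednesday's | 22 mM | 22 mM | 20 mM | 0.50 mM | run made earlier |  |
| Saturday's | 10 mM | 10 mM | 20 mM | 0.25 mM | run made earlier |  |
| violet | 10 mM | 10 mM | 20.0 mM | 0.50 mM |  | 40 h |
| teal | 10 mM | 10 mM | 20.0 mM | 0.50 mM |  | 50 h |

| run | time / h | left-handed product / % |
|---|---|---|
| Thursday's | 2.00 | 0 |
| Thursday's | 6.00 | 1.1 |
| Thursday's | 12.0 | 6.5 |
| Thursday's | 20.0 | 11.7 |
| Thursday's | 25.0 | 14.1 |
| Thursday's | 30.0 | 18.5 |
| Wednesday's | 2.00 | 0.4 |
| Wednesday's | 6.00 | 1.4 |
| Wednesday's | 12.0 | 2.9 |
| Wednesday's | 20.0 | 8.8 |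
| Wednesday's | 25.0 | 10.5 |
| Wednesday's | 30.0 | 12.0 |
| Saturday's | 3.00 | 0.8 |
| Saturday's | 8.00 | 1.8 |
| Saturday's | 15.0 | 8.1 |
| Saturday's | 25.0 | 15.5 |
| Saturday's | 30.0 | 19.1 |

(each reading ± 1 percentage point)

- catalyst is single-handed; left-handed substrate and right-handed substrate are mirror images of each other, charged as a racemate, each of them at the stated concentration
- solid, in amounts per volume of the solution: solid reagent
- the earlier runs were read with a standard deviation of 1 percentage point
- at the start none of the solid reagent is in solution

**What do you read first?** Fractions of the charge, on a logarithmic scale. From 20.0 h on, dividing summed fractions by summed times gives a pace of 0.00591 h⁻¹ for Thursday's run and 0.00417 h⁻¹ for Wednesday's.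

**And the charge?** Wednesday's larger charge gives the smaller fraction. The ratio of logarithms says pace falls as the charge to the power 0.769. A power of one would be zero order in substrate, with the same amount made per hour whatever the charge.

**Why not use the last readings?** They give 0.958, but that rests on one pair, each reading scattered by 1 percentage point. I keep the summed value, itself a reading.

**So, at 10 mM of each substrate?** Scaling Thursday's pace gives 0.00765 h⁻¹, the charge pace, the fraction of the charge becoming left-handed product per hour.

**Does precatalyst matter?** Saturday's run has violet's charge and 0.25 mM of precatalyst, and its pace is 0.00629 h⁻¹, slower than 0.00765 h⁻¹. That is a power of 0.282, itself a reading, smaller than the power on the charge.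

**Your answer?** Multiplying by time, I commit to 30.6% for violet and 38.2% for teal. The straight line past 30.0 h is an assumption. No reading shows right-handed product, so naming left-handed product as the larger is a guess.

The forecast names left-handed product for violet and left-handed product for teal, at 33% and 40%, slightly above my figures, holding that “the rate is essentially zero order in substrate”.

Violet gives 31.7% of left-handed product against 17.8% of right-handed product, and teal gives 39.9% against 22.4%.

    partner + catalyst + left-handed substrate → catalyst + left-handed product (k = 2.00 × 10⁵ L² mol⁻² h⁻¹)
    partner + catalyst + right-handed substrate → catalyst + right-handed product (k = 1.10 × 10⁵ L² mol⁻² h⁻¹)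
    left-handed substrate ⇌ right-handed substrate (k = 0.270 h⁻¹)
    solid reagent ⇌ partner, rate k4*(cs4 - [partner]) while solid is left; crystals form when [partner] > cs4 (solubility = 3.60 mM, k = 0.0860 h⁻¹)
    precatalyst → catalyst (k = 0.0290 h⁻¹)

In teal, with each step taken net, partner is made 0.984 times as fast as it is used at 25.6 h and 1.04 times at 50.0 h, when it stands at 0.564 mM. At 50.0 h in teal, the left-handed conversion uses partner 1.8 times as fast as the right-handed one, a selectivity factor. Teal's own pace is 0.00798 h⁻¹, just above 0.00765 h⁻¹. Read at 30 h, teal should hold 22.9% of left-handed product by the charge pace, and it holds 23.2%.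

The earlier runs and the new flask were computed for substances that don't exist.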